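(The data are calculated with made-up constants; scatter was added.)

| flask | starting material | capture agent | free catalyst | remark | time |
|---|---|---|---|---|---|
| south-west | 1.5 M | 0.15 M | 42 mM | run made earlier |  |
| west | 1.5 M | 0.15 M | 66 mM | run made earlier |  |
| east | 1.5 M | 0.075 M | 30 mM | run made earlier |  |
| eta | 1.5 M | 0.150 M | 30 mM |  | 5.0 min |
| delta | 1.5 M | 0.150 M | 30 mM |  | 2.5 min |

| run | time / min | product / % |
|---|---|---|
| south-west | 0.250 | 22.5 |
| south-west | 0.417 | 36.8 |
| south-west | 0.833 | 63.5 |
| south-west | 1.50 | 88.0 |
| south-west | 3.00 | 98.1 |
| west | 0.250 | 35.0 |
| west | 0.833 | 85.8 |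
| west | 1.33 | 97.0 |
| west | 2.00 | 99.2 |
| west | 3.00 | 98.5 |
| east | 0.250 | 17.1 |
| east | 0.417 | 28.0 |
| east | 0.833 | 50.6 |
| east | 1.50 | 77.9 |
| east | 3.00 | 98.1 |

(scatter of a reading: 0.3 percentage points)

- percentages count the starting material that a species holds: one spent catalyst counts as two
- the analysis behind the earlier runs scatters by 0.3 percentage points, standard deviation
- candidate steps: starting material + free catalyst -> catalyst intermediate A; capture agent + catalyst intermediate B -> trapped intermediate; catalyst intermediate B -> free catalyst + product; 2 catalyst intermediate A -> spent catalyst; catalyst intermediate A <-> catalyst intermediate B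

* the winner by amount of product, in percent of the starting material charged; "neither" if no more than 2 percentage points parts them (eta / delta / neither)
* how much product is there at the end, in percent of the starting material charged: eta
* how much product is there at the end, in percent of the starting material charged: delta

- Slowness here is counted in turnovers, one turnover being one product made by one catalyst.
- Eta and delta share N = 50.0, the turnover demand: starting material charged per free catalyst charged.
- First rung: the first reading of the south-west run gives a pace f = 32.1 min⁻¹ per catalyst, and the west run reads 31.8 min⁻¹. One turnover therefore takes about 1.87 s.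
- Next rung: τ = N/f = 1.56 min is the time the eta and delta charge needs at that opening pace, far longer than one turnover.
- On each run's own τ, the south-west run reads 88.0% after 1.35 τ. The west run reads 97.0% after 1.88 τ and 99.2% after 2.83 τ.
- Top rungs: delta is read at 1.61 τ, so my reckoning places delta between the first two of those readings, 88.0% and 97.0%. Eta is read at 3.21 τ, past the west reading of 99.2%, so my reckoning places eta near that reading and ahead of delta.
- The forecast says eta, with 98.2% for eta and 93% for delta, its delta value lying between my two readings: “Some catalyst is lost, so I expect nearer 93%.”
- The flask gives 98.7% for eta and 89.9% for delta, so eta wins, as forecast.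

    starting material + free catalyst → catalyst intermediate A (k = 1.70 L mol⁻¹ s⁻¹)
    capture agent + catalyst intermediate B → trapped intermediate (k = 5.20 L mol⁻¹ s⁻¹)
    catalyst intermediate B → free catalyst + product (k = 79.0 s⁻¹)
    2 catalyst intermediate A → spent catalyst (k = 0.0370 L mol⁻¹ s⁻¹)
    catalyst intermediate A ⇌ catalyst intermediate B (K = 5.00, k = 0.830 s⁻¹)

- At 0.850 min in eta, catalyst intermediate B releases product 110 times per capture into trapped intermediate, above N. That ratio, held over the whole demand, reckons 47.1% of the catalyst charged as trapped intermediate, and eta holds 46.4% at 5.00 min.
- The neighbour with 7.50 mM free catalyst has N = 200, above that ratio, so eta's ratio, held there, reckons one capture per catalyst charged by the time 53.1% of its charge is product. At 5.00 min it holds 40.7% product, with 78.7% of its catalyst trapped.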